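The route rests on opening the seven-membered ring between C2' of the resorcinol ring on benzofuran C3 (the carbon ortho to one oxygen and para to the other) and the ketone α-carbon that bears the 4-hydroxyphenyl group. The key step turns that α-carbon into a rhodium carbene, lets the electron-rich C2' attack it in a Friedel–Crafts-type closure of the seven-membered ring, and sets the only stereocentre through proton relay by a chiral spiro phosphoric acid, all in one operation. Its precursor is an achiral, perbenzylated 2,3-diarylbenzofuran that carries an α-aryl-α-diazo ketone on C4, made in five steps; hydrogenolysis then frees the five phenols.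

Key step: step 6

Assumption: no model fixes which enantiomer of the spiro phosphoric acid delivers the proton to the face that gives the (S)-centre in this ring system; both are equally available, and the one that gives (S)-13 is meant, the sense being checked in the first run.

Step 1
Reactants: 1 methyl 3-(benzyloxy)-5-hydroxybenzoate; 2 2-bromo-1-[3,5-bis(benzyloxy)phenyl]ethan-1-one
Product: 3 methyl 3-(benzyloxy)-5-{2-[3,5-bis(benzyloxy)phenyl]-2-oxoethoxy}benzoate
Conditions: K2CO3, acetone, reflux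
Reagents that add atoms: none
Why: Williamson ether synthesis: the phenoxide of 1 displaces the primary α-keto bromide of 2 by SN2, and the ester and benzyl ethers are inert to K2CO3.

Step 2
Reactants: 3 methyl 3-(benzyloxy)-5-{2-[3,5-bis(benzyloxy)phenyl]-2-oxoethoxy}benzoate
Product: 5 methyl 6-(benzyloxy)-3-[3,5-bis(benzyloxy)phenyl]-1-benzofuran-4-carboxylate, via dihydrobenzofuran-3-ol 4 (not isolated)
Conditions: Bi(OTf)3 (10 mol %), CH2Cl2, 40 °C
Reagents that add atoms: none
Why: Bi(OTf)3-catalysed cyclodehydration of an α-aryloxy ketone (intramolecular Friedel–Crafts hydroxyalkylation to carbinol 4, then loss of water to the aromatic furan), closing at the ring carbon between the ether oxygen and the ester because it is para to the benzyloxy group, which places the ester on C4 and the benzyloxy group on C6.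

Step 3
Reactants: 5 methyl 6-(benzyloxy)-3-[3,5-bis(benzyloxy)phenyl]-1-benzofuran-4-carboxylate; 6 1-(benzyloxy)-4-bromobenzene
Product: 7 methyl 6-(benzyloxy)-2-[4-(benzyloxy)phenyl]-3-[3,5-bis(benzyloxy)phenyl]-1-benzofuran-4-carboxylate
Conditions: Pd(OAc)2 (5 mol %), PCy3·HBF4 (10 mol %), PivOH (30 mol %), K2CO3, DMA, 100 °C
Reagents that add atoms: none
Why: Palladium-catalysed direct C–H arylation (pivalate-assisted concerted metalation–deprotonation) after oxidative addition of 6 to zerovalent palladium; C2–H is the only furan C–H and the most acidic one, so the aryl group enters there.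

Step 4
Reactants: 7 methyl 6-(benzyloxy)-2-[4-(benzyloxy)phenyl]-3-[3,5-bis(benzyloxy)phenyl]-1-benzofuran-4-carboxylate; 8 [4-(benzyloxy)phenyl]acetic acid
Product: 10 1-{6-(benzyloxy)-2-[4-(benzyloxy)phenyl]-3-[3,5-bis(benzyloxy)phenyl]-1-benzofuran-4-yl}-2-[4-(benzyloxy)phenyl]ethan-1-one (deoxybenzoin), via β-keto acid 9 (not isolated)
Conditions: 8, t-BuMgCl (2 equiv per 8), THF, 0 to 50 °C; then 7, 50 °C; then 2 M HCl, 50 °C
Reagents that add atoms: none
Why: Crossed Claisen condensation of the magnesium enediolate of 8 (Ivanov reagent) with the non-enolisable ester 7, the product being held as a chelated β-keto carboxylate that cannot add a second time, then decarboxylation of β-keto acid 9 on warm acidic work-up.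

Step 5
Reactants: 10 1-{6-(benzyloxy)-2-[4-(benzyloxy)phenyl]-3-[3,5-bis(benzyloxy)phenyl]-1-benzofuran-4-yl}-2-[4-(benzyloxy)phenyl]ethan-1-one
Product: 11 1-{6-(benzyloxy)-2-[4-(benzyloxy)phenyl]-3-[3,5-bis(benzyloxy)phenyl]-1-benzofuran-4-yl}-2-[4-(benzyloxy)phenyl]-2-diazoethan-1-one
Conditions: p-ABSA, DBU, MeCN, 0 °C to rt
Reagents that add atoms: p-ABSA (4-acetamidobenzenesulfonyl azide), CC(=O)Nc1ccc(cc1)S(=O)(=O)N=[N+]=[N-]
Why: Regitz diazo transfer: the DBU-generated enolate of the doubly activated (benzylic and α-keto) methylene attacks the terminal nitrogen of the sulfonyl azide and the sulfonamide is expelled.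

Step 6
Reactants: 11 1-{6-(benzyloxy)-2-[4-(benzyloxy)phenyl]-3-[3,5-bis(benzyloxy)phenyl]-1-benzofuran-4-yl}-2-[4-(benzyloxy)phenyl]-2-diazoethan-1-one
Product: 13 (S)-penta-O-benzylhopeafuran (seven-membered-ring ketone whose ring CH carbon bearing the 4-(benzyloxy)phenyl group is S), via cyclic enol 12 (not isolated)
Conditions: Rh2(O2CCPh3)4 (1 mol %), STRIP [6,6'-bis(2,4,6-triisopropylphenyl)-1,1'-spirobiindane-7,7'-diyl hydrogen phosphate] (5 mol %, enantiomer chosen for the configuration of 13), CHCl3, 4 Å molecular sieves, 0 °C, slow addition of 11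
Reagents that add atoms: none
Why: Rh2(O2CCPh3)4 turns the donor/acceptor diazo ketone into an electrophilic rhodium carbene at the future stereocentre, C2' of the 3,5-bis(benzyloxy)phenyl ring (ortho to one ether oxygen, para to the other) attacks it in a Friedel–Crafts-type aromatic substitution, and loss of the arenium proton and of the metal gives enol 12, which the spiro phosphoric acid ketonises as a chiral proton shuttle. The closest known reaction type is the formal insertion of α-aryl-α-diazo carbonyl compounds into C–H bonds of electron-rich arenes and into N–H bonds under cooperative dirhodium tetracarboxylate/chiral spiro phosphoric acid catalysis, where the enantioselectivity arises in the proton transfer. The seven-membered ring closes exo with respect to the Rh=C bond, the carbene carbon and C2' being held within bonding distance by the neighbouring C3 and C4 positions of the benzofuran. The new (S)-centre is controlled by the chiral phosphate pocket during C-protonation of the planar enol, not by the achiral metal complex. The step needs site selectivity (aromatic substitution over O-ylide formation, benzylic C–H insertion, insertion into water and carbene dimerisation), secured by the double alkoxy activation of C2', the equivalence of C2' and C6', the sieves and slow addition at high dilution. It also needs the acid-mediated proton transfer to outrun the uncatalysed 1,2-hydrogen shift, which the low temperature and the acidity of the arenium proton favour.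

Step 7
Reactants: 13 (S)-penta-O-benzylhopeafuran
Product: 14 (S)-hopeafuran
Conditions: H2 (1 atm), Pd/C (10 wt %), EtOAc–MeOH, rt
Reagents that add atoms: none
Why: Catalytic hydrogenolysis of the five benzylic C–O bonds on palladium under neutral conditions, which neither enolises the ketone (the S centre is kept) nor reduces the electron-rich, hindered aryl ketone at a comparable rate.

Compound list
1 | methyl 3-(benzyloxy)-5-hydroxybenzoate | COC(=O)c1cc(O)cc(OCc2ccccc2)c1 | starting material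
2 | 2-bromo-1-[3,5-bis(benzyloxy)phenyl]ethan-1-one | O=C(CBr)c1cc(OCc2ccccc2)cc(OCc2ccccc2)c1 | starting material
3 | methyl 3-(benzyloxy)-5-{2-[3,5-bis(benzyloxy)phenyl]-2-oxoethoxy}benzoate | COC(=O)c1cc(OCC(=O)c2cc(OCc3ccccc3)cc(OCc3ccccc3)c2)cc(OCc2ccccc2)c1 | intermediate
4 | methyl 6-(benzyloxy)-3-[3,5-bis(benzyloxy)phenyl]-3-hydroxy-2,3-dihydro-1-benzofuran-4-carboxylate (racemic carbinol) | COC(=O)c1cc(OCc2ccccc2)cc2OCC(O)(c3cc(OCc4ccccc4)cc(OCc4ccccc4)c3)c12 | intermediate
5 | methyl 6-(benzyloxy)-3-[3,5-bis(benzyloxy)phenyl]-1-benzofuran-4-carboxylate | COC(=O)c1cc(OCc2ccccc2)cc2occ(-c3cc(OCc4ccccc4)cc(OCc4ccccc4)c3)c12 | intermediate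
6 | 1-(benzyloxy)-4-bromobenzene | Brc1ccc(OCc2ccccc2)cc1 | starting material
7 | methyl 6-(benzyloxy)-2-[4-(benzyloxy)phenyl]-3-[3,5-bis(benzyloxy)phenyl]-1-benzofuran-4-carboxylate | COC(=O)c1cc(OCc2ccccc2)cc2oc(-c3ccc(OCc4ccccc4)cc3)c(-c3cc(OCc4ccccc4)cc(OCc4ccccc4)c3)c12 | intermediate
8 | [4-(benzyloxy)phenyl]acetic acid | OC(=O)Cc1ccc(OCc2ccccc2)cc1 | starting material
9 | 3-{6-(benzyloxy)-2-[4-(benzyloxy)phenyl]-3-[3,5-bis(benzyloxy)phenyl]-1-benzofuran-4-yl}-2-[4-(benzyloxy)phenyl]-3-oxopropanoic acid (racemic β-keto acid) | OC(=O)C(c1ccc(OCc2ccccc2)cc1)C(=O)c1cc(OCc2ccccc2)cc2oc(-c3ccc(OCc4ccccc4)cc3)c(-c3cc(OCc4ccccc4)cc(OCc4ccccc4)c3)c12 | intermediate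
10 | 1-{6-(benzyloxy)-2-[4-(benzyloxy)phenyl]-3-[3,5-bis(benzyloxy)phenyl]-1-benzofuran-4-yl}-2-[4-(benzyloxy)phenyl]ethan-1-one (deoxybenzoin) | O=C(Cc1ccc(OCc2ccccc2)cc1)c1cc(OCc2ccccc2)cc2oc(-c3ccc(OCc4ccccc4)cc3)c(-c3cc(OCc4ccccc4)cc(OCc4ccccc4)c3)c12 | intermediate
11 | 1-{6-(benzyloxy)-2-[4-(benzyloxy)phenyl]-3-[3,5-bis(benzyloxy)phenyl]-1-benzofuran-4-yl}-2-[4-(benzyloxy)phenyl]-2-diazoethan-1-one | [N-]=[N+]=C(c1ccc(OCc2ccccc2)cc1)C(=O)c1cc(OCc2ccccc2)cc2oc(-c3ccc(OCc4ccccc4)cc3)c(-c3cc(OCc4ccccc4)cc(OCc4ccccc4)c3)c12 | intermediate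
12 | enol tautomer of 13: the seven-membered ring holds C(OH)=C[4-(benzyloxy)phenyl] between benzofuran C4 and C2' of the bis(benzyloxy)phenyl ring (no stereocentre) | OC1=C(c2ccc(OCc3ccccc3)cc2)c2c(OCc3ccccc3)cc(OCc3ccccc3)cc2-c2c(-c3ccc(OCc4ccccc4)cc3)oc3cc(OCc4ccccc4)cc1c23 | intermediate
13 | (S)-penta-O-benzylhopeafuran (ring CH bearing the 4-(benzyloxy)phenyl group is S) | O=C1c2cc(OCc3ccccc3)cc3oc(-c4ccc(OCc5ccccc5)cc4)c(c23)-c2cc(OCc3ccccc3)cc(OCc3ccccc3)c2[C@@H]1c1ccc(OCc2ccccc2)cc1 | intermediate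
14 | (S)-hopeafuran (ring CH bearing the 4-hydroxyphenyl group is S) | O=C1c2cc(O)cc3oc(-c4ccc(O)cc4)c(c23)-c2cc(O)cc(O)c2[C@@H]1c1ccc(O)cc1 | target

Total step count: 7. Longest linear sequence: 7 steps (1 to 14).

Steps most likely to fail

Step 6. The proton transfer may give poor facial selectivity if the uncatalysed 1,2-hydrogen shift or an acid-free ketonisation competes. The carbene may also be diverted into dimerisation, O-ylide formation or protonation of the diazo carbon by the acid. The fallback sets out from ester 7 and comes back at 13, with the stereocentre set by a reagent-controlled epoxidation. DIBAL-H (CH2Cl2, −78 °C) should give the benzylic alcohol F1, and MnO2 (CH2Cl2) the aldehyde F2. Horner–Wadsworth–Emmons olefination with diethyl [4-(benzyloxy)benzyl]phosphonate (NaH, THF) should give the E-stilbene F3. Shi epoxidation with the enantiomer of the D-fructose-derived ketone (made from L-sorbose), Oxone and K2CO3 in MeCN–dimethoxymethane–aqueous buffer at 0 °C should give the (S,S)-trans-epoxide F4. Bi(OTf)3 or BF3·OEt2 in CH2Cl2 at −78 °C should then open the epoxide at the carbon bearing the 4-(benzyloxy)phenyl group. C2' attacks in a 7-endo Friedel–Crafts mode anti to the departing oxygen, which closes the seven-membered ring with inversion and gives the trans alcohol F5 (carbinol carbon R, aryl-bearing carbon S). Buffered Dess–Martin oxidation removes the carbinol centre and returns to 13.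

Step 4. Acylation of the enediolate by the ester may stay incomplete because the C3 aryl group shields the C4 ester, and retro-Claisen cleavage may occur on work-up. The fallback sets out from 7 and comes back at 10. i-PrMgCl with N,O-dimethylhydroxylamine hydrochloride (THF, −20 °C) should convert the ester into the Weinreb amide F6. [4-(Benzyloxy)benzyl]magnesium chloride (from 4-(benzyloxy)benzyl chloride and Mg, THF, 0 °C) should then add once, and the chelated tetrahedral adduct collapses on work-up to deoxybenzoin 10.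

Step 7. Cleavage of five ethers may be slow enough that over-reduction of the aryl ketone, or erosion at the enolisable centre on long contact with the catalyst, begins to compete. The fallback sets out from 10 and comes back at 14, changing the protecting groups before any stereocentre exists. BCl3 with pentamethylbenzene as cation scavenger (CH2Cl2, −78 °C) should give the pentaphenol deoxybenzoin F7. TBSCl and imidazole (DMF) should give the penta-TBS ether F8, and diazo transfer as in step 5 the diazo ketone F9. Closure as in step 6 should pass through the enol F10 to the (S)-penta-TBS ketone F11. Et3N·3HF (THF, 0 °C), a non-basic and only weakly acidic fluoride source, should then free 14.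

Further compounds
F1 | step 6 | {6-(benzyloxy)-2-[4-(benzyloxy)phenyl]-3-[3,5-bis(benzyloxy)phenyl]-1-benzofuran-4-yl}methanol | OCc1cc(OCc2ccccc2)cc2oc(-c3ccc(OCc4ccccc4)cc3)c(-c3cc(OCc4ccccc4)cc(OCc4ccccc4)c3)c12
F2 | step 6 | 6-(benzyloxy)-2-[4-(benzyloxy)phenyl]-3-[3,5-bis(benzyloxy)phenyl]-1-benzofuran-4-carbaldehyde | O=Cc1cc(OCc2ccccc2)cc2oc(-c3ccc(OCc4ccccc4)cc3)c(-c3cc(OCc4ccccc4)cc(OCc4ccccc4)c3)c12
F3 | step 6 | 6-(benzyloxy)-2-[4-(benzyloxy)phenyl]-3-[3,5-bis(benzyloxy)phenyl]-4-{(E)-2-[4-(benzyloxy)phenyl]ethenyl}-1-benzofuran | C(c1ccccc1)Oc1ccc(/C=C/c2cc(OCc3ccccc3)cc3oc(-c4ccc(OCc5ccccc5)cc4)c(-c4cc(OCc5ccccc5)cc(OCc5ccccc5)c4)c23)cc1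
F4 | step 6 | (S,S)-trans-epoxide of F3: (2S,3S)-2-[4-(benzyloxy)phenyl]-3-{6-(benzyloxy)-2-[4-(benzyloxy)phenyl]-3-[3,5-bis(benzyloxy)phenyl]-1-benzofuran-4-yl}oxirane | C(c1ccccc1)Oc1ccc(cc1)[C@@H]1O[C@H]1c1cc(OCc2ccccc2)cc2oc(-c3ccc(OCc4ccccc4)cc3)c(-c3cc(OCc4ccccc4)cc(OCc4ccccc4)c3)c12
F5 | step 6 | trans alcohol corresponding to 13 (C=O replaced by CHOH; carbinol carbon R, aryl-bearing carbon S) | O[C@H]1c2cc(OCc3ccccc3)cc3oc(-c4ccc(OCc5ccccc5)cc4)c(c23)-c2cc(OCc3ccccc3)cc(OCc3ccccc3)c2[C@@H]1c1ccc(OCc2ccccc2)cc1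
F6 | step 4 | 6-(benzyloxy)-2-[4-(benzyloxy)phenyl]-3-[3,5-bis(benzyloxy)phenyl]-N-methoxy-N-methyl-1-benzofuran-4-carboxamide | CON(C)C(=O)c1cc(OCc2ccccc2)cc2oc(-c3ccc(OCc4ccccc4)cc3)c(-c3cc(OCc4ccccc4)cc(OCc4ccccc4)c3)c12
F7 | step 7 | 1-[3-(3,5-dihydroxyphenyl)-6-hydroxy-2-(4-hydroxyphenyl)-1-benzofuran-4-yl]-2-(4-hydroxyphenyl)ethan-1-one | O=C(Cc1ccc(O)cc1)c1cc(O)cc2oc(-c3ccc(O)cc3)c(-c3cc(O)cc(O)c3)c12
F8 | step 7 | penta-O-TBS ether of F7 | O=C(Cc1ccc(O[Si](C)(C)C(C)(C)C)cc1)c1cc(O[Si](C)(C)C(C)(C)C)cc2oc(-c3ccc(O[Si](C)(C)C(C)(C)C)cc3)c(-c3cc(O[Si](C)(C)C(C)(C)C)cc(O[Si](C)(C)C(C)(C)C)c3)c12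
F9 | step 7 | α-diazo ketone of F8 | [N-]=[N+]=C(c1ccc(O[Si](C)(C)C(C)(C)C)cc1)C(=O)c1cc(O[Si](C)(C)C(C)(C)C)cc2oc(-c3ccc(O[Si](C)(C)C(C)(C)C)cc3)c(-c3cc(O[Si](C)(C)C(C)(C)C)cc(O[Si](C)(C)C(C)(C)C)c3)c12
F10 | step 7 | enol tautomer of F11 (no stereocentre) | OC1=C(c2ccc(O[Si](C)(C)C(C)(C)C)cc2)c2c(O[Si](C)(C)C(C)(C)C)cc(O[Si](C)(C)C(C)(C)C)cc2-c2c(-c3ccc(O[Si](C)(C)C(C)(C)C)cc3)oc3cc(O[Si](C)(C)C(C)(C)C)cc1c23
F11 | step 7 | (S)-penta-O-TBS-hopeafuran | O=C1c2cc(O[Si](C)(C)C(C)(C)C)cc3oc(-c4ccc(O[Si](C)(C)C(C)(C)C)cc4)c(c23)-c2cc(O[Si](C)(C)C(C)(C)C)cc(O[Si](C)(C)C(C)(C)C)c2[C@@H]1c1ccc(O[Si](C)(C)C(C)(C)C)cc1
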